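Every mole charged stays on the books, as Q or D still unchanged or as X, E, J or L, so the entries of a flask, taken as fractions of the charge, sum to one. Q stands at 0.20 M in these flasks, and what moves is f, the fraction of the charge that is D.

| flask | Q | D | remark | time |
|---|---|---|---|---|
| autumn | 0.20 M | 0.061 M | run made earlier |  |
| summer | 0.20 M | 0.19 M | run made earlier |  |
| dusk | 0.20 M | 0.56 M | run made earlier |  |
| ash | 0.20 M | 0.0500 M |  | 2.0 d |
| cedar | 0.20 M | 0.100 M |  | 2.0 d |
| maple | 0.20 M | 0.200 M |  | 2.0 d |
| larch | 0.20 M | 0.400 M |  | 2.0 d |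
| alder | 0.20 M | 0.800 M |  | 2.0 d |

| run | time / h | X / % | E / % |
|---|---|---|---|
| autumn | 3.00 | 3.5 | 15.1 |
| autumn | 8.00 | 7.9 | 31.7 |
| autumn | 15.0 | 10.6 | 46.9 |
| autumn | 25.0 | 12.8 | 59.2 |
| autumn | 30.0 | 13.7 | 62.6 |
| summer | 2.50 | 1.8 | 23.9 |
| summer | 5.00 | 3.8 | 37.3 |
| summer | 10.0 | 5.9 | 51.2 |
| summer | 20.0 | 8.8 | 64.6 |
| summer | 30.0 | 10.1 | 70.8 |
| dusk | 3.00 | 1.8 | 38.1 |
| dusk | 8.00 | 3.4 | 60.4 |
| dusk | 15.0 | 5.4 | 71.0 |
| dusk | 25.0 | 6.6 | 77.2 |
| dusk | 30.0 | 6.2 | 78.9 |

(each reading ± 0.3 percentage points)

- what may be going on: Q <-> D; Q -> X; D -> E; X <-> E; D <-> L; X <-> J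
- "hardly changes" means that all values lie within two and a half points (for a concentration: within two and a half percent of the largest)

- share of X in all that became X or E or J for ash, cedar, maple, larch, alder, in this order
- how that number moves from the first to the last of them (rises, then falls / falls, then rises / falls all the way / hardly changes / rises all the way)

We open the ledger at 30.0 h, the last reading. Autumn has f = 0.234 and holds X at 13.7%; dusk has f = 0.737 and holds X at 6.2%. If each mole goes its way by first-order steps, any flask is a mixture of two end flasks, pure Q and pure D, and X is a straight line in f. We call its drop per unit of f the D penalty, 0.149: the X a mole of charge gives up by being D and not Q. Summer tests the line: at f = 0.487 it says 9.93%, the reading is 10.1%, and the scatter is 0.3 percentage points.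

Solved at the ends, the books read as follows. A mole of Q has put 0.172 into X and 0.550 into E, which leaves 0.278 open. A mole of D has put 0.0228 into X and 0.874 into E, which leaves 0.103 open.

The share of X, its selectivity, is X over X, E and J together, and that sum cannot exceed the charge. So if X holds its level up to 2.0 d, X on the line is a floor for the share. Our floor is 14.2% for ash and 5.26% for alder. A falling floor does not by itself make the share fall, for the share also has X, E and J below the line. But J is unread, and on the books X and E together rise from 0.722 for a mole of Q to 0.897 for a mole of D, while X drops. So we commit to a share that falls all the way.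

The forecast stands above that floor with the same fall, at 16.1%, 13.7%, 10.9%, 8.1% and 6%, falls all the way: “D therefore goes mainly to E”. The flasks give 16.1%, 13.9%, 11.3%, 8.68% and 6.60%, falls all the way.

    Q ⇌ D (K = 1.10, k = 9.10 × 10⁻⁴ min⁻¹)
    Q → X (k = 3.60 × 10⁻⁴ min⁻¹)
    D → E (k = 0.00440 min⁻¹)
    X ⇌ E (K = 23.0, k = 1.10 × 10⁻⁴ min⁻¹)
    D ⇌ L (K = 94.0, k = 2.80 × 10⁻⁴ min⁻¹)
    X ⇌ J (K = 0.510, k = 0.00280 min⁻¹)

Starting from the ash share of 16.1%, the D penalty carried to maple at f = 0.500 gives 11.6%, and maple stands at 11.3%. Carried to alder at f = 0.800, it gives 7.16% against 6.60%. The largest single effect on that fall is the step from D to E: with that step taken away, the change from ash to alder goes from −9.5 points to 1.3 points.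

All runs were computed on assumed constants; the scatter is artificial.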